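## Retrosynthetic overview

1. The target comes from a C2-symmetric 5,5',7,7'-tetraphenol by O-methylation of one of its two equivalent 7-OH groups; the tetraphenol comes from its tetrabenzyl ether.
2. Both pyranone rings (ring C of each half) are closed last and together through the O1–C8a bonds, by intramolecular SNAr of the C2 alkoxides onto ortho-fluoro aryl ketones. C2 keeps its configuration, so a syn-aldol becomes a 2,3-cis flavanone.
3. The ring A aryl ketones come from double addition of an ortho-fluoroaryllithium to a C2-symmetric cis-fused bis-γ-lactone.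
4. Key disconnection: C2–C3 and C2'–C3' by a two-fold intermolecular Evans syn-aldol reaction of a succinyl bis(oxazolidinone) with 4-methoxybenzaldehyde. It sets all four stereocentres; lactonisation releases the auxiliary.
5. Ring order: rings A and B are bought as arenes, then the temporary bis-lactone, then both rings C.

Assumption: the SMILES is read as (2R,3R,2'R,3'R), i.e. H-2/H-3 cis in both chromanone rings; the unprimed half is the 5,7-dihydroxy unit and the primed half the 5-hydroxy-7-methoxy unit.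

## Route

Step 1
Reactants: 1 5-fluorobenzene-1,3-diol
Product: 2 1,3-bis(benzyloxy)-5-fluorobenzene
Conditions: BnBr (2.2 equiv), K2CO3, DMF, rt
Reagents that add atoms: benzyl bromide, BrCc1ccccc1
Why: Double Williamson O-benzylation of the two phenols (SN2 on benzyl bromide); no stereocentre is involved.

Step 2
Reactants: 2 1,3-bis(benzyloxy)-5-fluorobenzene
Product: 3 1,5-bis(benzyloxy)-2-bromo-3-fluorobenzene
Conditions: NBS (1.0 equiv), MeCN, 0 °C to rt
Reagents that add atoms: N-bromosuccinimide, O=C1CCC(=O)N1Br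
Why: Electrophilic aromatic bromination goes para to one benzyloxy group at the position flanked by F and OBn (the site between the two OBn groups is more hindered), and one equivalent of NBS stops at the monobromide.

Step 3
Reactants: 4 (4R)-4-benzyl-1,3-oxazolidin-2-one; 5 succinyl chloride
Product: 7 1,4-bis[(4R)-4-benzyl-2-oxo-1,3-oxazolidin-3-yl]butane-1,4-dione, via lithium oxazolidinide 6 (not isolated)
Conditions: 4 (2.0 equiv), n-BuLi (2.0 equiv), THF, −78 °C; then 5 (1.0 equiv), −78 to 0 °C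
Reagents that add atoms: none
Why: Two-fold N-acylation of the lithiated Evans auxiliary by the diacid chloride at low temperature; the auxiliary stereocentres are not touched.

Step 4
Reactants: 7 1,4-bis[(4R)-4-benzyl-2-oxo-1,3-oxazolidin-3-yl]butane-1,4-dione; 8 4-methoxybenzaldehyde
Product: 11 (3R,3aR,6R,6aR)-3,6-bis(4-methoxyphenyl)tetrahydrofuro[3,4-c]furan-1,4-dione, via bis(boron enolate) 9 (not isolated), via bis-aldol diol 10 (not isolated)
Conditions: Bu2BOTf (2.4 equiv), i-Pr2NEt (2.8 equiv), CH2Cl2, 0 °C; 8 (2.6 equiv), −78 to 0 °C; pH 7 buffer, MeOH, 30% H2O2, 0 °C; then Et3N (0.3 equiv), CH2Cl2, rt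
Reagents that add atoms: none
Why: Two-fold Evans syn-aldol reaction in which each (Z)-boron enolate reacts through a closed Zimmerman–Traxler transition state on the face left open by the (4R)-benzyl group, setting R at both carbinol carbons and both α-carbons, after which each γ-hydroxyl acylates on the distal imide carbonyl to give the cis-fused bis-lactone and free auxiliary, a double closure that only the C2-symmetric syn,syn diastereomer can complete.

Step 5
Reactants: 3 1,5-bis(benzyloxy)-2-bromo-3-fluorobenzene; 11 (3R,3aR,6R,6aR)-3,6-bis(4-methoxyphenyl)tetrahydrofuro[3,4-c]furan-1,4-dione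
Product: 13 (2R,3R)-1,4-bis[2,4-bis(benzyloxy)-6-fluorophenyl]-2,3-bis[(R)-hydroxy(4-methoxyphenyl)methyl]butane-1,4-dione, via aryllithium 12 (not isolated)
Conditions: 3 (2.4 equiv), n-BuLi (2.3 equiv), THF, −78 °C, 20 min; 11 in THF, −78 °C, 2 h; AcOH in THF at −78 °C, then warm
Reagents that add atoms: none
Why: Bromine–lithium exchange gives an ortho-fluoroaryllithium that is stable at −78 °C and adds once to each γ-lactone carbonyl (the lithium lactolate does not collapse before the cold acidic quench, so no tertiary alcohol forms), while the four stereocentres are not involved and the bridgehead carbons cannot epimerise in the cis-fused bicycle.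

Step 6
Reactants: 13 (2R,3R)-1,4-bis[2,4-bis(benzyloxy)-6-fluorophenyl]-2,3-bis[(R)-hydroxy(4-methoxyphenyl)methyl]butane-1,4-dione
Product: 15 (2R,2'R,3R,3'R)-5,5',7,7'-tetrakis(benzyloxy)-2,2'-bis(4-methoxyphenyl)-[3,3'-bichromane]-4,4'-dione, via dilithium dialkoxide 14 (not isolated)
Conditions: LiN(SiMe3)2 (2.05 equiv), THF–DMPU (5:1), −78 to 0 °C; AcOH at 0 °C
Reagents that add atoms: none
Why: Two intramolecular SNAr reactions (6-exo) in which each C2 alkoxide displaces the fluoride ortho to its own aryl ketone, so the C2–O bond is never broken (2R retained, the syn-aldol relationship becomes 2,3-cis), and stoichiometric base at low temperature with an acidic quench limits C3 enolisation and retro-aldol cleavage.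

Step 7
Reactants: 15 (2R,2'R,3R,3'R)-5,5',7,7'-tetrakis(benzyloxy)-2,2'-bis(4-methoxyphenyl)-[3,3'-bichromane]-4,4'-dione
Product: 16 (2R,2'R,3R,3'R)-5,5',7,7'-tetrahydroxy-2,2'-bis(4-methoxyphenyl)-[3,3'-bichromane]-4,4'-dione
Conditions: H2 (1 atm), 10% Pd/C, EtOAc–MeOH (1:1), rt
Reagents that add atoms: none
Why: Catalytic hydrogenolysis of the four O-benzyl ethers under neutral conditions is far faster than cleavage of the hindered C2–O1 benzylic aryl ether, so the base-labile cis stereocentres are untouched.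

Step 8
Reactants: 16 (2R,2'R,3R,3'R)-5,5',7,7'-tetrahydroxy-2,2'-bis(4-methoxyphenyl)-[3,3'-bichromane]-4,4'-dione
Product: 17 (2R,2'R,3R,3'R)-5,5',7-trihydroxy-7'-methoxy-2,2'-bis(4-methoxyphenyl)-[3,3'-bichromane]-4,4'-dione
Conditions: CH2N2 (0.9 equiv, Et2O solution, slow addition), MeOH–Et2O, 0 °C; recovered 16 recycled
Reagents that add atoms: diazomethane, C=[N+]=[N-]
Why: Diazomethane O-methylation touches only the acidic 7-OH groups (the 5-OH groups are hydrogen-bonded to C4=O) without any base that could epimerise C3, and sub-stoichiometric reagent gives the mono-ether statistically (about half per pass) beside the 7,7'-dimethyl ether and recovered 16.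

## Compound list

1 | 5-fluorobenzene-1,3-diol | Oc1cc(O)cc(F)c1 | starting material
2 | 1,3-bis(benzyloxy)-5-fluorobenzene | Fc1cc(OCc2ccccc2)cc(OCc2ccccc2)c1 | intermediate
3 | 1,5-bis(benzyloxy)-2-bromo-3-fluorobenzene | Fc1cc(OCc2ccccc2)cc(OCc2ccccc2)c1Br | intermediate
4 | (4R)-4-benzyl-1,3-oxazolidin-2-one | O=C1N[C@H](Cc2ccccc2)CO1 | starting material
5 | succinyl chloride (butanedioyl dichloride) | O=C(Cl)CCC(Cl)=O | starting material
6 | lithium (4R)-4-benzyl-2-oxo-1,3-oxazolidin-3-ide | [Li+].O=C1[N-][C@H](Cc2ccccc2)CO1 | intermediate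
7 | 1,4-bis[(4R)-4-benzyl-2-oxo-1,3-oxazolidin-3-yl]butane-1,4-dione | O=C(CCC(=O)N1[C@H](Cc2ccccc2)COC1=O)N1[C@H](Cc2ccccc2)COC1=O | intermediate
8 | 4-methoxybenzaldehyde | COc1ccc(C=O)cc1 | starting material
9 | (1Z,3Z)-1,4-bis[(4R)-4-benzyl-2-oxo-1,3-oxazolidin-3-yl]buta-1,3-diene-1,4-diyl bis(dibutylborinate) | CCCCB(CCCC)O/C(=C\C=C(/OB(CCCC)CCCC)N1[C@H](Cc2ccccc2)COC1=O)N1[C@H](Cc2ccccc2)COC1=O | intermediate
10 | (2R,3R)-1,4-bis[(4R)-4-benzyl-2-oxo-1,3-oxazolidin-3-yl]-2,3-bis[(R)-hydroxy(4-methoxyphenyl)methyl]butane-1,4-dione | COc1ccc([C@H](O)[C@H](C(=O)N2[C@H](Cc3ccccc3)COC2=O)[C@@H](C(=O)N2[C@H](Cc3ccccc3)COC2=O)[C@@H](O)c2ccc(OC)cc2)cc1 | intermediate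
11 | (3R,3aR,6R,6aR)-3,6-bis(4-methoxyphenyl)tetrahydrofuro[3,4-c]furan-1,4-dione (cis-fused, both aryl groups exo) | COc1ccc([C@@H]2OC(=O)[C@@H]3[C@H]2C(=O)O[C@H]3c2ccc(OC)cc2)cc1 | intermediate
12 | [2,4-bis(benzyloxy)-6-fluorophenyl]lithium | [Li]c1c(F)cc(OCc2ccccc2)cc1OCc1ccccc1 | intermediate
13 | (2R,3R)-1,4-bis[2,4-bis(benzyloxy)-6-fluorophenyl]-2,3-bis[(R)-hydroxy(4-methoxyphenyl)methyl]butane-1,4-dione (may equilibrate with its bis-lactol form) | COc1ccc([C@H](O)[C@H](C(=O)c2c(F)cc(OCc3ccccc3)cc2OCc2ccccc2)[C@@H](C(=O)c2c(F)cc(OCc3ccccc3)cc2OCc2ccccc2)[C@@H](O)c2ccc(OC)cc2)cc1 | intermediate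
14 | dilithium dialkoxide of 13 | COc1ccc([C@H]([O-])[C@H](C(=O)c2c(F)cc(OCc3ccccc3)cc2OCc2ccccc2)[C@@H](C(=O)c2c(F)cc(OCc3ccccc3)cc2OCc2ccccc2)[C@@H]([O-])c2ccc(OC)cc2)cc1.[Li+].[Li+] | intermediate
15 | (2R,2'R,3R,3'R)-5,5',7,7'-tetrakis(benzyloxy)-2,2'-bis(4-methoxyphenyl)-[3,3'-bichromane]-4,4'-dione | COc1ccc([C@@H]2Oc3cc(OCc4ccccc4)cc(OCc4ccccc4)c3C(=O)[C@@H]2[C@H]2C(=O)c3c(OCc4ccccc4)cc(OCc4ccccc4)cc3O[C@H]2c2ccc(OC)cc2)cc1 | intermediate
16 | (2R,2'R,3R,3'R)-5,5',7,7'-tetrahydroxy-2,2'-bis(4-methoxyphenyl)-[3,3'-bichromane]-4,4'-dione | COc1ccc([C@@H]2Oc3cc(O)cc(O)c3C(=O)[C@@H]2[C@H]2C(=O)c3c(O)cc(O)cc3O[C@H]2c2ccc(OC)cc2)cc1 | intermediate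
17 | (2R,2'R,3R,3'R)-5,5',7-trihydroxy-7'-methoxy-2,2'-bis(4-methoxyphenyl)-[3,3'-bichromane]-4,4'-dione | COc1ccc([C@@H]2Oc3cc(O)cc(O)c3C(=O)[C@@H]2[C@H]2C(=O)c3c(O)cc(OC)cc3O[C@H]2c2ccc(OC)cc2)cc1 | target

## Step count and risks

Total steps: 8. Longest linear sequence: 6 steps (steps 3, 4, 5, 6, 7, 8 from 4; equally steps 1, 2, 5, 6, 7, 8 from 1).

Step 6 is the most exposed. The alkoxides of 13 are aldolates, so retro-aldol cleavage competes with ring closure. Once a ring has formed, any remaining base can enolise C3 and turn the kinetic 2,3-cis flavanone into the trans isomer or open it to a chalcone. The fallback sets out from 13: both carbinols are silylated (Me3SiCl, imidazole, CH2Cl2, 0 °C) to give the bis(trimethylsilyl ether) F1. The ring closure is then run as a fluoride-catalysed desilylative SNAr (CsF 10 mol %, DMF, rt). Each Si–O bond is exchanged for the aryl–O bond with loss of Me3SiF, so only a catalytic amount of alkoxide is present at any time and no stoichiometric base remains beside the product. This comes back to the route at 15.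

Step 4 is the next risk. Double enolisation of the bis-imide may stop at the mono-enolate, which after one aldol reaction would lactonise early. The second aldol reaction, next to the first new stereocentre, may also be less selective than a simple Evans case. The fallback sets out from 8: Knoevenagel–Doebner condensation with malonic acid (pyridine, piperidine, 90 °C) gives (E)-4-methoxycinnamic acid F2. Oxidative β,β-dimerisation of F2 with Tl(OCOCF3)3 and BF3·OEt2 in CF3CO2H–CH2Cl2 gives the racemic exo,exo bis-lactone, with both benzylic cations trapped by the carboxyl groups. The racemate is 11 together with its mirror-image bis-lactone F3, and preparative chiral SFC separates them. This comes back to the route at 11.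

Step 8 cannot exceed about half conversion to 17 per pass because the two 7-OH groups of 16 are equivalent. The fallback moves the differentiation of the two halves to the aryl ketone stage and sets out from 11:
- 11 is treated with only 1.0 equiv of 12 at −78 °C and the mono-adduct keto-lactone F4 is isolated; unreacted 11 is recovered.
- 1-Fluoro-3,5-dimethoxybenzene is brominated (NBS, MeCN) to 2-bromo-1-fluoro-3,5-dimethoxybenzene F5 and lithiated (n-BuLi, THF, −78 °C) to (2-fluoro-4,6-dimethoxyphenyl)lithium F6.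
- F6 (2.2 equiv) is added to F4 to give the unsymmetrical bis(hydroxy ketone) F7.
- Ring closure as in step 6, through its dilithium dialkoxide F8, gives the mixed bis-flavanone F9, which carries 5,7-dibenzyloxy groups on one half and 5,7-dimethoxy groups on the other.
- BCl3 with pentamethylbenzene (CH2Cl2, −78 to 0 °C) removes both benzyl groups and, through chelation to the neighbouring C4' carbonyl, only the 5'-methyl ether. The 7'-OMe and both 4-methoxyphenyl ethers stay.

This comes back to the route at 17.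

Further compounds
F1 | step 6 | (2R,3R)-1,4-bis[2,4-bis(benzyloxy)-6-fluorophenyl]-2,3-bis[(R)-(4-methoxyphenyl)(trimethylsilyloxy)methyl]butane-1,4-dione | COc1ccc([C@H](O[Si](C)(C)C)[C@H](C(=O)c2c(F)cc(OCc3ccccc3)cc2OCc2ccccc2)[C@@H](C(=O)c2c(F)cc(OCc3ccccc3)cc2OCc2ccccc2)[C@@H](O[Si](C)(C)C)c2ccc(OC)cc2)cc1
F2 | step 4 | (E)-4-methoxycinnamic acid | COc1ccc(/C=C/C(=O)O)cc1
F3 | step 4 | (3S,3aS,6S,6aS)-3,6-bis(4-methoxyphenyl)tetrahydrofuro[3,4-c]furan-1,4-dione | COc1ccc([C@H]2OC(=O)[C@H]3[C@@H]2C(=O)O[C@@H]3c2ccc(OC)cc2)cc1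
F4 | step 8 | (3R,4R,5R)-4-[2,4-bis(benzyloxy)-6-fluorobenzoyl]-3-[(R)-hydroxy(4-methoxyphenyl)methyl]-5-(4-methoxyphenyl)oxolan-2-one | COc1ccc([C@@H]2OC(=O)[C@@H]([C@@H](O)c3ccc(OC)cc3)[C@H]2C(=O)c2c(F)cc(OCc3ccccc3)cc2OCc2ccccc2)cc1
F5 | step 8 | 2-bromo-1-fluoro-3,5-dimethoxybenzene | COc1cc(F)c(Br)c(OC)c1
F6 | step 8 | (2-fluoro-4,6-dimethoxyphenyl)lithium | [Li]c1c(F)cc(OC)cc1OC
F7 | step 8 | (2R,3R)-1-[2,4-bis(benzyloxy)-6-fluorophenyl]-4-(2-fluoro-4,6-dimethoxyphenyl)-2,3-bis[(R)-hydroxy(4-methoxyphenyl)methyl]butane-1,4-dione | COc1ccc([C@H](O)[C@H](C(=O)c2c(F)cc(OCc3ccccc3)cc2OCc2ccccc2)[C@@H](C(=O)c2c(F)cc(OC)cc2OC)[C@@H](O)c2ccc(OC)cc2)cc1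
F8 | step 8 | dilithium dialkoxide of F7 | COc1ccc([C@H]([O-])[C@H](C(=O)c2c(F)cc(OCc3ccccc3)cc2OCc2ccccc2)[C@@H](C(=O)c2c(F)cc(OC)cc2OC)[C@@H]([O-])c2ccc(OC)cc2)cc1.[Li+].[Li+]
F9 | step 8 | (2R,2'R,3R,3'R)-5,7-bis(benzyloxy)-5',7'-dimethoxy-2,2'-bis(4-methoxyphenyl)-[3,3'-bichromane]-4,4'-dione | COc1ccc([C@@H]2Oc3cc(OCc4ccccc4)cc(OCc4ccccc4)c3C(=O)[C@@H]2[C@H]2C(=O)c3c(OC)cc(OC)cc3O[C@H]2c2ccc(OC)cc2)cc1
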